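The route rests on disconnecting the C2–C3 bond of the pyranone ring (ring C). An enantioselective dirhodium-carbenoid C–H insertion joins the carbenoid carbon of an aryl diazomethyl ketone (future C3, next to C4=O on ring A) to the OCH2 carbon of a benzyl aryl ether (future C2), closing ring C and creating the C2 stereocentre in one operation. The step exploits that C2 is a methine bound to O1 and to the electron-rich ring B, a doubly activated C–H site six atoms from the carbenoid. The precursor is an achiral 2-(benzyloxy)aryl diazo ketone whose 7-oxygen and side-chain oxygen are tied in a silaketal ring, made by silicon-tethered ring-closing metathesis to fix the (Z)-alkene.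

Key step: step 7

Remark: the SMILES is read as (2S) at C2 and (Z) in the side chain (CH2OH cis to the ring CH2); 1 is taken as a catalogue compound; the sense of induction of the chiral dirhodium catalyst cannot be predicted with certainty, so the catalyst antipode that delivers (2S) is the one used.

Step 1
Reactants: 1 1-(3-allyl-2,4-dihydroxyphenyl)ethan-1-one; 2 2-methylprop-2-en-1-ol
Product: 4 1-[3-allyl-4-({diisopropyl[(2-methylprop-2-en-1-yl)oxy]silyl}oxy)-2-hydroxyphenyl]ethan-1-one, via alkoxychlorosilane 3 (not isolated)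
Conditions: iPr2SiCl2 (3 equiv), Et3N, CH2Cl2, 0 °C, slow addition of 2; excess silane removed in vacuo; then 1, imidazole, DMF, 0 °C to rt
Reagents that add atoms: dichlorodiisopropylsilane CC(C)[Si](Cl)(Cl)C(C)C
Why: Stepwise substitution at silicon (unsymmetrical silaketal formation) should silylate only the 4-OH, because the 2-OH is hydrogen-bonded to the acetyl group and flanked on both sides.

Step 2
Reactants: 4 open-chain silaketal diene
Product: 5 1-[(5Z)-8-hydroxy-5-methyl-2,2-di(propan-2-yl)-4,7-dihydro-1,3,2-benzodioxasilonin-9-yl]ethan-1-one (nine-membered cyclic silaketal)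
Conditions: second-generation Hoveyda–Grubbs catalyst (5–10 mol %), 1,4-benzoquinone (10 mol %), toluene (0.002 M), 80 °C, argon sparge
Reagents that add atoms: none
Why: Temporary silicon-tethered ring-closing metathesis joins the allyl and methallyl groups held on adjacent ring positions, and the benzo-fused nine-membered ring can hold only the cis ring alkene, which is the (Z)-trisubstituted alkene of the side chain.

Step 3
Reactants: 6 3,4-dihydroxybenzaldehyde
Product: 7 3,4-bis[(tert-butyldimethylsilyl)oxy]benzaldehyde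
Conditions: TBSCl (2.4 equiv), imidazole, DMF, rt
Reagents that add atoms: tert-butyldimethylsilyl chloride CC(C)(C)[Si](C)(C)Cl
Why: Standard silyl ether formation on both phenols leaves the aldehyde untouched.

Step 4
Reactants: 7 3,4-bis[(tert-butyldimethylsilyl)oxy]benzaldehyde
Product: 8 {3,4-bis[(tert-butyldimethylsilyl)oxy]phenyl}methanol
Conditions: NaBH4, MeOH/THF, 0 °C
Reagents that add atoms: none
Why: Borohydride reduction of an aryl aldehyde is fast at 0 °C, and the aryl silyl ethers should tolerate the short exposure.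

Step 5
Reactants: 5 cyclic silaketal phenol; 8 {3,4-bis[(tert-butyldimethylsilyl)oxy]phenyl}methanol
Product: 9 1-{(5Z)-8-({3,4-bis[(tert-butyldimethylsilyl)oxy]phenyl}methoxy)-5-methyl-2,2-di(propan-2-yl)-4,7-dihydro-1,3,2-benzodioxasilonin-9-yl}ethan-1-one
Conditions: PPh3, DIAD, THF, 0 °C to rt
Reagents that add atoms: none
Why: In this Mitsunobu etherification the acidic chelated phenol displaces the primary benzylic oxyphosphonium under neutral conditions that spare every Si–O bond.

Step 6
Reactants: 9 benzyl aryl ether methyl ketone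
Product: 11 2-diazo-1-{(5Z)-8-({3,4-bis[(tert-butyldimethylsilyl)oxy]phenyl}methoxy)-5-methyl-2,2-di(propan-2-yl)-4,7-dihydro-1,3,2-benzodioxasilonin-9-yl}ethan-1-one, via trifluoroacetyl ketone 10 (not isolated)
Conditions: LiN(SiMe3)2, THF, −78 °C; CF3CO2CH2CF3, −78 °C; aq. NH4Cl work-up; then MsN3, Et3N, H2O (1 equiv), MeCN, rt
Reagents that add atoms: methanesulfonyl azide CS(=O)(=O)N=[N+]=[N-]; 2,2,2-trifluoroethyl trifluoroacetate O=C(OCC(F)(F)F)C(F)(F)F (its CF3CO group is carried only by 10)
Why: In this Danheiser detrifluoroacetylative diazo transfer the methyl-ketone enolate is trifluoroacetylated to the activated 1,3-diketone 10, which takes the diazo group from the sulfonyl azide and loses the trifluoroacetyl group as the N-acylsulfonamide.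

Step 7
Reactants: 11 aryl diazomethyl ketone
Product: 12 (2S)-3′,4′-bis[(tert-butyldimethylsilyl)oxy]flavanone bearing the (Z)-configured nine-membered diisopropylsilaketal ring across O7 and C8 (7-O–Si(iPr)2–O–CH2–C(CH3)=CH–CH2–C8)
Conditions: Rh2(PTTL)4 [dirhodium tetrakis(N-phthaloyl-tert-leucinate)] (2 mol %), CH2Cl2, 0 °C, 11 added by syringe pump over 4 h
Reagents that add atoms: none
Why: The divalent-rhodium dimer expels N2 from 11 to give an electrophilic acceptor carbenoid at the future C3, which inserts into one of the two enantiotopic benzylic O–CH2 hydrogens through a concerted, asynchronous three-centre transition state with hydride-transfer character, forming the C2–C3 bond and releasing the catalyst. The closest known reaction type is the dirhodium-carboxylate-catalysed intramolecular C–H insertion of 2-alkoxyaryl α-diazo ketones to chroman-4-ones, including its asymmetric form with chiral carboxylates. Ring C closes in the six-membered (1,6-insertion) mode, the only C–H insertion open to the carbenoid, because the 1,5-position is the ether oxygen and every other C–H bond would require bridging meta positions of ring A or a ring of eight or more atoms. The single new stereocentre C2 is set by the chiral carboxylate pocket of the catalyst (catalyst control, no substrate stereocentre), the catalyst enantiomer being chosen to give (2S). The step needs insertion to outrun attack of the ether oxygen on the carbenoid (oxonium ylide, then 1,2-benzyl shift to a benzofuranone) and intermolecular carbene reactions; the substrate helps because O1 is a weakly basic aryl ether conjugated to the ortho carbonyl and buried between two ortho substituents, the target C–H is doubly activated by O1 and the 3,4-bis(silyloxy)phenyl ring, and slow addition keeps the diazo concentration low.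

Step 8
Reactants: 12 silyl-protected (2S)-flavanone
Product: 13 (2S)-2-(3,4-dihydroxyphenyl)-7-hydroxy-8-[(2Z)-4-hydroxy-3-methylbut-2-en-1-yl]-2,3-dihydro-4H-chromen-4-one (target)
Conditions: HF·pyridine, pyridine, THF, 0 °C to rt; quench with Me3SiOMe
Reagents that add atoms: none
Why: Fluoride cleavage of all four Si–O bonds (two aryl silyl ethers and the silaketal) under buffered, weakly acidic conditions generates no phenoxide, so neither retro-oxa-Michael ring opening (racemisation at C2) nor ionisation of the allylic alcohol is expected.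

Compound list
1 | 1-(3-allyl-2,4-dihydroxyphenyl)ethan-1-one (3′-allyl-2′,4′-dihydroxyacetophenone) | CC(=O)c1ccc(O)c(CC=C)c1O | starting material
2 | 2-methylprop-2-en-1-ol | CC(=C)CO | starting material
3 | chloro(diisopropyl)[(2-methylprop-2-en-1-yl)oxy]silane | CC(C)[Si](Cl)(OCC(C)=C)C(C)C | intermediate
4 | 1-[3-allyl-4-({diisopropyl[(2-methylprop-2-en-1-yl)oxy]silyl}oxy)-2-hydroxyphenyl]ethan-1-one | CC(=O)c1ccc(O[Si](OCC(C)=C)(C(C)C)C(C)C)c(CC=C)c1O | intermediate
5 | 1-[(5Z)-8-hydroxy-5-methyl-2,2-di(propan-2-yl)-4,7-dihydro-1,3,2-benzodioxasilonin-9-yl]ethan-1-one | C/C1=C/Cc2c(ccc(C(C)=O)c2O)O[Si](C(C)C)(C(C)C)OC1 | intermediate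
6 | 3,4-dihydroxybenzaldehyde | O=Cc1ccc(O)c(O)c1 | starting material
7 | 3,4-bis[(tert-butyldimethylsilyl)oxy]benzaldehyde | O=Cc1ccc(O[Si](C)(C)C(C)(C)C)c(O[Si](C)(C)C(C)(C)C)c1 | intermediate
8 | {3,4-bis[(tert-butyldimethylsilyl)oxy]phenyl}methanol | OCc1ccc(O[Si](C)(C)C(C)(C)C)c(O[Si](C)(C)C(C)(C)C)c1 | intermediate
9 | 1-{(5Z)-8-({3,4-bis[(tert-butyldimethylsilyl)oxy]phenyl}methoxy)-5-methyl-2,2-di(propan-2-yl)-4,7-dihydro-1,3,2-benzodioxasilonin-9-yl}ethan-1-one | C/C1=C/Cc2c(ccc(C(C)=O)c2OCc3ccc(O[Si](C)(C)C(C)(C)C)c(O[Si](C)(C)C(C)(C)C)c3)O[Si](C(C)C)(C(C)C)OC1 | intermediate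
10 | 1-{(5Z)-8-({3,4-bis[(tert-butyldimethylsilyl)oxy]phenyl}methoxy)-5-methyl-2,2-di(propan-2-yl)-4,7-dihydro-1,3,2-benzodioxasilonin-9-yl}-4,4,4-trifluorobutane-1,3-dione | C/C1=C/Cc2c(ccc(C(=O)CC(=O)C(F)(F)F)c2OCc3ccc(O[Si](C)(C)C(C)(C)C)c(O[Si](C)(C)C(C)(C)C)c3)O[Si](C(C)C)(C(C)C)OC1 | intermediate
11 | 2-diazo-1-{(5Z)-8-({3,4-bis[(tert-butyldimethylsilyl)oxy]phenyl}methoxy)-5-methyl-2,2-di(propan-2-yl)-4,7-dihydro-1,3,2-benzodioxasilonin-9-yl}ethan-1-one | C/C1=C/Cc2c(ccc(C(=O)C=[N+]=[N-])c2OCc3ccc(O[Si](C)(C)C(C)(C)C)c(O[Si](C)(C)C(C)(C)C)c3)O[Si](C(C)C)(C(C)C)OC1 | intermediate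
12 | (2S)-3′,4′-bis[(tert-butyldimethylsilyl)oxy]flavanone with the (Z)-configured diisopropylsilaketal ring 7-O–Si(iPr)2–O–CH2–C(CH3)=CH–CH2–C8 | C/C1=C/Cc2c(ccc3c2O[C@H](c4ccc(O[Si](C)(C)C(C)(C)C)c(O[Si](C)(C)C(C)(C)C)c4)CC3=O)O[Si](C(C)C)(C(C)C)OC1 | intermediate
13 | (2S)-2-(3,4-dihydroxyphenyl)-7-hydroxy-8-[(2Z)-4-hydroxy-3-methylbut-2-en-1-yl]-2,3-dihydro-4H-chromen-4-one | C/C(=C/Cc1c(O)ccc2c1O[C@H](c1ccc(O)c(O)c1)CC2=O)CO | target

Total step count: 8. Longest linear sequence: 6 steps (1 → 4 → 5 → 9 → 11 → 12 → 13; the ring B branch 6 → 7 → 8 → 9 is equally long).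

Steps most likely to fail

1. Step 7. The carbenoid may be intercepted by the lone pair of the ether oxygen (five-membered oxonium ylide followed by 1,2-shift of the benzyl group) faster than it inserts, and discrimination between the two benzylic hydrogens may be incomplete. The fallback sets out from 9 and comes back at 12. Ketone 9 is converted (KN(SiMe3)2, THF, −78 °C; Ac2O) into the enol acetate F1. DDQ (2,6-dichloropyridine, LiClO4, 4 Å sieves, 1,2-dichloroethane, rt) should abstract hydride from the electron-rich benzylic ether CH2 to give an aryloxy-stabilised benzylic cation. The enol acetate carbon attacks this cation in a six-membered closure (oxidative C–H cleavage followed by Mukaiyama-type cyclisation, known for benzylic ethers carrying enol acetates). This forms the same C2–C3 bond and, after loss of the acetyl group, gives the racemic silaketal flavanone F2. Kinetic resolution by asymmetric transfer hydrogenation (RuCl(p-cymene)[(R,R)-TsDPEN], HCO2H/Et3N, EtOAc, rt, stopped near half conversion) should reduce the (2R)-enantiomer to the cis-(2R,4R)-flavan-4-ol F3 and leave 12, which is separated by chromatography.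

2. Step 2. Closure of a nine-membered ring may lose to intermolecular metathesis (oligomers) and to ruthenium-hydride migration of the allyl double bond into conjugation with ring A. The fallback sets out from 1 (and uses 8) and comes back at 13; it fixes the (Z)-alkene in an unstrained seven-membered lactone instead.
   - Acylation of the 4-OH of 1 with methacryloyl chloride (Et3N, CH2Cl2, 0 °C) gives 4-acetyl-2-allyl-3-hydroxyphenyl 2-methylprop-2-enoate F4.
   - Ring-closing metathesis (second-generation Grubbs catalyst, toluene, 80 °C) gives 7-acetyl-6-hydroxy-3-methyl-1-benzoxepin-2(5H)-one F5, whose ring alkene is necessarily cis.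
   - Mitsunobu etherification with 8 (PPh3, DIAD, THF) gives the lactone benzyl ether F6.
   - Excess iBu2AlH (CH2Cl2, −78 °C) reduces lactone and ketone to the (Z)-allylic alcohol triol F7.
   - TBSCl (2.1 equiv) with imidazole silylates the phenol and the primary alcohol to give the bis-silyl carbinol F8.
   - Dess–Martin periodinane restores the methyl ketone F9.
   - Diazo transfer as in step 6 proceeds through the trifluoroacetyl ketone F10 to the diazo ketone F11.
   - C–H insertion as in step 7 gives the tetrakis-silyl (2S)-flavanone F12, and HF·pyridine as in step 8 gives 13.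

3. Step 5. The phenol, hydrogen-bonded and flanked on both sides, may attack the oxyphosphonium too slowly, so that the hydrazide is alkylated instead or the electron-rich benzylic alcohol ionises and decomposes. The fallback sets out from 8 (with 5) and comes back at 9. Alcohol 8 is converted (Cl3CCN, DBU cat., CH2Cl2, 0 °C) into the benzyl trichloroacetimidate F13. Acid-catalysed benzylation of 5 (TMSOTf cat., CH2Cl2, −40 °C) then proceeds through the silyloxy-stabilised benzylic cation, which does not depend on the nucleophilicity of the phenol, and gives 9.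

Further compounds
F1 | step 7 | 1-{(5Z)-8-({3,4-bis[(tert-butyldimethylsilyl)oxy]phenyl}methoxy)-5-methyl-2,2-di(propan-2-yl)-4,7-dihydro-1,3,2-benzodioxasilonin-9-yl}ethenyl acetate | C/C1=C/Cc2c(ccc(C(=C)OC(C)=O)c2OCc3ccc(O[Si](C)(C)C(C)(C)C)c(O[Si](C)(C)C(C)(C)C)c3)O[Si](C(C)C)(C(C)C)OC1
F2 | step 7 | racemic form of 12 | C/C1=C/Cc2c(ccc3c2OC(c4ccc(O[Si](C)(C)C(C)(C)C)c(O[Si](C)(C)C(C)(C)C)c4)CC3=O)O[Si](C(C)C)(C(C)C)OC1
F3 | step 7 | cis-(2R,4R)-flavan-4-ol derived from the (2R)-enantiomer of F2 | C/C1=C/Cc2c(ccc3c2O[C@@H](c4ccc(O[Si](C)(C)C(C)(C)C)c(O[Si](C)(C)C(C)(C)C)c4)C[C@H]3O)O[Si](C(C)C)(C(C)C)OC1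
F4 | step 2 | 4-acetyl-2-allyl-3-hydroxyphenyl 2-methylprop-2-enoate | CC(=O)c1ccc(OC(=O)C(C)=C)c(CC=C)c1O
F5 | step 2 | 7-acetyl-6-hydroxy-3-methyl-1-benzoxepin-2(5H)-one | CC1=CCc2c(O)c(C(C)=O)ccc2OC1=O
F6 | step 2 | 7-acetyl-6-({3,4-bis[(tert-butyldimethylsilyl)oxy]phenyl}methoxy)-3-methyl-1-benzoxepin-2(5H)-one | CC1=CCc2c(OCc3ccc(O[Si](C)(C)C(C)(C)C)c(O[Si](C)(C)C(C)(C)C)c3)c(C(C)=O)ccc2OC1=O
F7 | step 2 | 3-({3,4-bis[(tert-butyldimethylsilyl)oxy]phenyl}methoxy)-4-(1-hydroxyethyl)-2-[(2Z)-4-hydroxy-3-methylbut-2-en-1-yl]phenol | C/C(=C/Cc1c(O)ccc(C(C)O)c1OCc1ccc(O[Si](C)(C)C(C)(C)C)c(O[Si](C)(C)C(C)(C)C)c1)CO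
F8 | step 2 | 1-[2-({3,4-bis[(tert-butyldimethylsilyl)oxy]phenyl}methoxy)-4-[(tert-butyldimethylsilyl)oxy]-3-{(2Z)-4-[(tert-butyldimethylsilyl)oxy]-3-methylbut-2-en-1-yl}phenyl]ethan-1-ol | C/C(=C/Cc1c(O[Si](C)(C)C(C)(C)C)ccc(C(C)O)c1OCc1ccc(O[Si](C)(C)C(C)(C)C)c(O[Si](C)(C)C(C)(C)C)c1)CO[Si](C)(C)C(C)(C)C
F9 | step 2 | 1-[2-({3,4-bis[(tert-butyldimethylsilyl)oxy]phenyl}methoxy)-4-[(tert-butyldimethylsilyl)oxy]-3-{(2Z)-4-[(tert-butyldimethylsilyl)oxy]-3-methylbut-2-en-1-yl}phenyl]ethan-1-one | C/C(=C/Cc1c(O[Si](C)(C)C(C)(C)C)ccc(C(C)=O)c1OCc1ccc(O[Si](C)(C)C(C)(C)C)c(O[Si](C)(C)C(C)(C)C)c1)CO[Si](C)(C)C(C)(C)C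
F10 | step 2 | 4,4,4-trifluoro-1-aryl-butane-1,3-dione derived from F9 | C/C(=C/Cc1c(O[Si](C)(C)C(C)(C)C)ccc(C(=O)CC(=O)C(F)(F)F)c1OCc1ccc(O[Si](C)(C)C(C)(C)C)c(O[Si](C)(C)C(C)(C)C)c1)CO[Si](C)(C)C(C)(C)C
F11 | step 2 | 2-diazo-1-aryl-ethan-1-one derived from F9 | C/C(=C/Cc1c(O[Si](C)(C)C(C)(C)C)ccc(C(=O)C=[N+]=[N-])c1OCc1ccc(O[Si](C)(C)C(C)(C)C)c(O[Si](C)(C)C(C)(C)C)c1)CO[Si](C)(C)C(C)(C)C
F12 | step 2 | (2S)-7,3′,4′-tris[(tert-butyldimethylsilyl)oxy]-8-{(2Z)-4-[(tert-butyldimethylsilyl)oxy]-3-methylbut-2-en-1-yl}flavanone | C/C(=C/Cc1c(O[Si](C)(C)C(C)(C)C)ccc2c1O[C@H](c1ccc(O[Si](C)(C)C(C)(C)C)c(O[Si](C)(C)C(C)(C)C)c1)CC2=O)CO[Si](C)(C)C(C)(C)C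
F13 | step 5 | {3,4-bis[(tert-butyldimethylsilyl)oxy]phenyl}methyl 2,2,2-trichloroacetimidate | N=C(OCc1ccc(O[Si](C)(C)C(C)(C)C)c(O[Si](C)(C)C(C)(C)C)c1)C(Cl)(Cl)Cl
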